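**Plan**

- Retrosynthesis: remove the two aryl silyl ethers, then cut C3–C2 of the dihydrofuran ring. C3 is traced to an aldehyde carbon on C5' and C2 to the OCH2 carbon of a 2-hydroxy-2-methylpropyl ether on O6'. Then cut the C5'–CHO bond, the O6'–CH2 bond, the C3'–prenyl bond (traced to an O6'-prenyl ether by a Claisen–Cope sequence) and the C1'–acyl bond, back to phloroglucinol.
- Forward: ring B (anisole) arrives with the nitrile. Ring A (phloroglucinol) is acylated and its substituents are placed one at a time under hydrogen-bond and ortho/para control. The dihydrofuran ring is closed in the step before the final deprotection.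
- Enabling feature: C3 of the dihydrofuran sits on ring-A carbon C3a, next to C7a, which carries the ring oxygen O1. A carbene-type centre at C3 (made from an aldehyde) is therefore 1,5 to the hydrogens on C2 of an ArO–CH2–C(CH3)2OH ether, and O1 weakens those C–H bonds.
- Stereochemistry: the single stereocentre C2 (S) is created in the ring closure from an achiral precursor, by choice between the enantiotopic OCH2 hydrogens under control of a chiral cobalt porphyrin. No later step touches it.
- Ring-A locants used below: C1' acyl, O2', C3' prenyl, O4', C5' (bears C3 of the dihydrofuran), O6' (becomes O1).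

Key step: step 10

Remarks on the chemistry:
- [Co(P*)] is the cobalt complex (divalent cobalt) of the D2-symmetric porphyrin dianion P* = 5,15-bis(3,5-di-tert-butylphenyl)-10,20-bis[2,6-bis(2,2-dimethylcyclopropanecarboxamido)phenyl]porphyrin.
- The sense of induction at the OCH2 group cannot be predicted with certainty. The ligand antipode that gives the 2S product is used.

**Route**

Step 1
Reactants: 1 phloroglucinol (benzene-1,3,5-triol); 2 3-(4-methoxyphenyl)propanenitrile
Product: 4 1-(2,4,6-trihydroxyphenyl)-3-(4-methoxyphenyl)propan-1-one, via ketiminium chloride 3 (not isolated)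
Conditions: HCl (g), ZnCl2 (cat.), Et2O, 0 °C to rt; then H2O, reflux
Reagents that add atoms: water, O
Why: Houben–Hoesch acylation, in which the protonated nitrile attacks the symmetric, highly nucleophilic phloroglucinol once (the precipitated ketiminium salt resists a second acylation) and hydrolysis gives the aryl ketone, while the less electron-rich anisole ring and its methyl ether are untouched.

Step 2
Reactants: 4 1-(2,4,6-trihydroxyphenyl)-3-(4-methoxyphenyl)propan-1-one
Product: 5 1-[6-hydroxy-2,4-bis(methoxymethoxy)phenyl]-3-(4-methoxyphenyl)propan-1-one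
Conditions: MOMCl (2.2 equiv), iPr2NEt, CH2Cl2, 0 °C to rt
Reagents that add atoms: chloromethyl methyl ether (MOMCl), COCCl
Why: O-alkylation with an alpha-chloro ether, in which the para hydroxyl and one of the two equivalent ortho hydroxyls react while the last ortho hydroxyl stays free because it is held in a hydrogen bond to the ketone, as is usual for 2,4,6-trihydroxyaryl ketones.

Step 3
Reactants: 5 1-[6-hydroxy-2,4-bis(methoxymethoxy)phenyl]-3-(4-methoxyphenyl)propan-1-one; 6 1-bromo-3-methylbut-2-ene (prenyl bromide)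
Product: 7 1-[2,4-bis(methoxymethoxy)-6-(3-methylbut-2-en-1-yloxy)phenyl]-3-(4-methoxyphenyl)propan-1-one
Conditions: K2CO3, acetone, reflux
Reagents that add atoms: 6 1-bromo-3-methylbut-2-ene, CC(C)=CCBr
Why: Williamson etherification of the only free (chelated) phenoxide with a reactive allylic bromide under carbonate conditions that favour O- over C-alkylation.

Step 4
Reactants: 7 1-[2,4-bis(methoxymethoxy)-6-(3-methylbut-2-en-1-yloxy)phenyl]-3-(4-methoxyphenyl)propan-1-one
Product: 10 1-[6-hydroxy-2,4-bis(methoxymethoxy)-3-(3-methylbut-2-en-1-yl)phenyl]-3-(4-methoxyphenyl)propan-1-one, via ortho-dienone 8 (not isolated), via para-dienone 9 (not isolated)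
Conditions: PhNEt2, 200 °C (sealed tube)
Reagents that add atoms: none
Why: aromatic Claisen rearrangement to the free ortho carbon C5', then Cope rearrangement to the para carbon C3' and enolisation (para-Claisen–Cope sequence), should place a linear prenyl group between the two MOM ethers and free the 6'-phenol, as established for the corresponding 6'-prenyloxy-2',4'-bis(methoxymethoxy)acetophenone.

Step 5
Reactants: 10 1-[6-hydroxy-2,4-bis(methoxymethoxy)-3-(3-methylbut-2-en-1-yl)phenyl]-3-(4-methoxyphenyl)propan-1-one; 11 2,2-dimethyloxirane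
Product: 12 1-[6-(2-hydroxy-2-methylpropoxy)-2,4-bis(methoxymethoxy)-3-(3-methylbut-2-en-1-yl)phenyl]-3-(4-methoxyphenyl)propan-1-one
Conditions: K2CO3 (0.3 equiv), DMF, 100 °C (sealed tube)
Reagents that add atoms: 11 2,2-dimethyloxirane, CC1(C)CO1
Why: base-catalysed SN2 opening of the epoxide by the only free phenoxide at the unsubstituted CH2 should give the primary aryl ether carrying the tertiary alcohol.

Step 6
Reactants: 12 1-[6-(2-hydroxy-2-methylpropoxy)-2,4-bis(methoxymethoxy)-3-(3-methylbut-2-en-1-yl)phenyl]-3-(4-methoxyphenyl)propan-1-one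
Product: 13 1-[2,4-dihydroxy-6-(2-hydroxy-2-methylpropoxy)-3-(3-methylbut-2-en-1-yl)phenyl]-3-(4-methoxyphenyl)propan-1-one
Conditions: HCl (conc., 5 equiv), MeOH, rt to 40 °C; NaHCO3 quench
Reagents that add atoms: none
Why: acid-catalysed acetal exchange with methanol frees both phenols, and dilute HCl in methanol near room temperature is the standard deprotection for prenylated phloroglucinol ketones, mild enough to spare the prenyl double bond, the tertiary alcohol and the aryl alkyl ethers.

Step 7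
Reactants: 13 1-[2,4-dihydroxy-6-(2-hydroxy-2-methylpropoxy)-3-(3-methylbut-2-en-1-yl)phenyl]-3-(4-methoxyphenyl)propan-1-one; 14 paraformaldehyde (formaldehyde)
Product: 15 2,4-dihydroxy-6-(2-hydroxy-2-methylpropoxy)-5-[3-(4-methoxyphenyl)propanoyl]-3-(3-methylbut-2-en-1-yl)benzaldehyde
Conditions: MgCl2, Et3N, (CH2O)n, MeCN, reflux
Reagents that add atoms: 14 paraformaldehyde, C=O
Why: magnesium-mediated ortho-formylation (Casnati–Skattebøl reaction), in which the magnesium phenoxide of the 4'-OH delivers formaldehyde to its only free ortho carbon C5' (the last unsubstituted position of ring A) and the benzylic alkoxide is oxidised to the aldehyde by hydride transfer to a second formaldehyde, under basic conditions that leave the prenyl group alone.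

Step 8
Reactants: 15 2,4-dihydroxy-6-(2-hydroxy-2-methylpropoxy)-5-[3-(4-methoxyphenyl)propanoyl]-3-(3-methylbut-2-en-1-yl)benzaldehyde
Product: 16 2,4-bis[(tert-butyldimethylsilyl)oxy]-6-(2-hydroxy-2-methylpropoxy)-5-[3-(4-methoxyphenyl)propanoyl]-3-(3-methylbut-2-en-1-yl)benzaldehyde
Conditions: TBSCl (3 equiv), imidazole, DMAP (cat.), DMF, rt to 40 °C
Reagents that add atoms: tert-butyldimethylsilyl chloride (TBSCl), CC(C)(C)[Si](C)(C)Cl
Why: phenol silylation that leaves the tertiary alcohol untouched; silicon on O4' places no hydrogen 1,5 to the future carbene carbon (unlike MOM, benzyl or methyl), and both groups are removed by fluoride at the end.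

Step 9
Reactants: 16 2,4-bis[(tert-butyldimethylsilyl)oxy]-6-(2-hydroxy-2-methylpropoxy)-5-[3-(4-methoxyphenyl)propanoyl]-3-(3-methylbut-2-en-1-yl)benzaldehyde
Product: 17 N'-[(E)-{2,4-bis[(tert-butyldimethylsilyl)oxy]-6-(2-hydroxy-2-methylpropoxy)-5-[3-(4-methoxyphenyl)propanoyl]-3-(3-methylbut-2-en-1-yl)phenyl}methylidene]-2,4,6-tri(propan-2-yl)benzenesulfonohydrazide
Conditions: 2,4,6-(iPr)3C6H2SO2NHNH2 (1.1 equiv), MgSO4, THF, rt
Reagents that add atoms: 2,4,6-tri(propan-2-yl)benzenesulfonohydrazide, CC(C)c1cc(C(C)C)c(S(=O)(=O)NN)c(C(C)C)c1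
Why: condensation of the aldehyde with a sulfonyl hydrazide, in which the ketone (flanked by two ortho substituents) should not compete; the triisopropylbenzenesulfonyl group is chosen because its hydrazone salts release the diazo compound near 40 °C (Bamford–Stevens reaction).

Step 10
Reactants: 17 N'-[(E)-{2,4-bis[(tert-butyldimethylsilyl)oxy]-6-(2-hydroxy-2-methylpropoxy)-5-[3-(4-methoxyphenyl)propanoyl]-3-(3-methylbut-2-en-1-yl)phenyl}methylidene]-2,4,6-tri(propan-2-yl)benzenesulfonohydrazide
Product: 19 1-[(2S)-4,6-bis[(tert-butyldimethylsilyl)oxy]-2-(2-hydroxypropan-2-yl)-5-(3-methylbut-2-en-1-yl)-2,3-dihydro-1-benzofuran-7-yl]-3-(4-methoxyphenyl)propan-1-one, via aryldiazomethane 18 (not isolated)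
Conditions: [Co(P*)] (5 mol%), Cs2CO3 (2 equiv), 1,4-dioxane, 40 °C, N2
Reagents that add atoms: none
Why: Proposed new method: Cs2CO3 eliminates the arenesulfinate from 17 to give aryldiazomethane 18, which the divalent cobalt metalloradical converts with loss of N2 into an alpha-cobalt benzyl radical (trivalent cobalt); this radical abstracts a hydrogen from the ArO–CH2 group through a six-membered transition state (1,5-hydrogen atom transfer), and the alpha-aryloxy radical then displaces cobalt from the benzylic carbon, forming the C3–C2 bond and returning divalent cobalt. The closest known reaction types are the enantioselective cobalt amidoporphyrin radical 1,5-C–H alkylation with aldehyde-derived aryldiazomethanes that closes 2-substituted indolines, and the non-asymmetric metalloporphyrin carbene C–H insertion of ortho-alkoxyaryl sulfonylhydrazone salts to 2,3-dihydrobenzofurans; new here is the asymmetric closure onto a non-benzylic ArO–CH2 bond of a hexasubstituted arene. The dihydrofuran ring closes in the 5-exo-tet mode (intramolecular homolytic substitution at the cobalt-bound carbon). C2 is the only new stereocentre and is under catalyst control: the chiral cyclopropanecarboxamide walls of P*, which can hydrogen-bond to the substrate, decide which enantiotopic hydrogen is removed and which face of the alpha-oxy radical bonds to C3, and the ligand antipode that gives 2S is used. The step needs site selectivity for the side-chain OCH2 and tolerance of the alkene, ketone and free tertiary alcohol: the other ortho oxygen carries silicon with no hydrogen in a 1,5 relationship, the prenyl CH2 is meta and cannot reach the radical centre, and the cobalt-bound carbon radical is not an electrophilic carbene, so it should neither insert into O–H bonds nor add readily to a trisubstituted electron-rich alkene or a hindered ketone.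

Step 11
Reactants: 19 1-[(2S)-4,6-bis[(tert-butyldimethylsilyl)oxy]-2-(2-hydroxypropan-2-yl)-5-(3-methylbut-2-en-1-yl)-2,3-dihydro-1-benzofuran-7-yl]-3-(4-methoxyphenyl)propan-1-one
Product: 20 1-[(2S)-4,6-dihydroxy-2-(2-hydroxypropan-2-yl)-5-(3-methylbut-2-en-1-yl)-2,3-dihydro-1-benzofuran-7-yl]-3-(4-methoxyphenyl)propan-1-one (CNP0150199.1)
Conditions: Bu4NF, AcOH (1:1, 3 equiv), THF, 0 °C to rt
Reagents that add atoms: none
Why: fluoride cleavage of the two aryl silyl ethers, buffered with acetic acid so that the acylphloroglucinol is not exposed to strong base; C2 is an ether carbon without an acidic hydrogen and should keep its configuration.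

**Compound list**

1 | phloroglucinol (benzene-1,3,5-triol) | Oc1cc(O)cc(O)c1 | starting material
2 | 3-(4-methoxyphenyl)propanenitrile | COc1ccc(CCC#N)cc1 | starting material
3 | 3-(4-methoxyphenyl)-1-(2,4,6-trihydroxyphenyl)propan-1-iminium chloride (not isolated) | COc1ccc(CCC(=[NH2+])c2c(O)cc(O)cc2O)cc1.[Cl-] | intermediate
4 | 1-(2,4,6-trihydroxyphenyl)-3-(4-methoxyphenyl)propan-1-one | COc1ccc(CCC(=O)c2c(O)cc(O)cc2O)cc1 | intermediate
5 | 1-[6-hydroxy-2,4-bis(methoxymethoxy)phenyl]-3-(4-methoxyphenyl)propan-1-one | COc1ccc(CCC(=O)c2c(O)cc(OCOC)cc2OCOC)cc1 | intermediate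
6 | 1-bromo-3-methylbut-2-ene (prenyl bromide) | CC(C)=CCBr | starting material
7 | 1-[2,4-bis(methoxymethoxy)-6-(3-methylbut-2-en-1-yloxy)phenyl]-3-(4-methoxyphenyl)propan-1-one | COc1ccc(CCC(=O)c2c(OCC=C(C)C)cc(OCOC)cc2OCOC)cc1 | intermediate
8 | ortho-dienone: 2-[3-(4-methoxyphenyl)propanoyl]-3,5-bis(methoxymethoxy)-6-(2-methylbut-3-en-2-yl)cyclohexa-2,4-dien-1-one (not isolated, racemic at C6) | O=C1C(C(C)(C)C=C)C(OCOC)=CC(OCOC)=C1C(=O)CCc1ccc(OC)cc1 | intermediate
9 | para-dienone: 2-[3-(4-methoxyphenyl)propanoyl]-3,5-bis(methoxymethoxy)-4-(3-methylbut-2-en-1-yl)cyclohexa-2,5-dien-1-one (not isolated) | O=C1C=C(OCOC)C(CC=C(C)C)C(OCOC)=C1C(=O)CCc1ccc(OC)cc1 | intermediate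
10 | 1-[6-hydroxy-2,4-bis(methoxymethoxy)-3-(3-methylbut-2-en-1-yl)phenyl]-3-(4-methoxyphenyl)propan-1-one | COc1ccc(CCC(=O)c2c(O)cc(OCOC)c(CC=C(C)C)c2OCOC)cc1 | intermediate
11 | 2,2-dimethyloxirane | CC1(C)CO1 | starting material
12 | 1-[6-(2-hydroxy-2-methylpropoxy)-2,4-bis(methoxymethoxy)-3-(3-methylbut-2-en-1-yl)phenyl]-3-(4-methoxyphenyl)propan-1-one | COc1ccc(CCC(=O)c2c(OCC(C)(C)O)cc(OCOC)c(CC=C(C)C)c2OCOC)cc1 | intermediate
13 | 1-[2,4-dihydroxy-6-(2-hydroxy-2-methylpropoxy)-3-(3-methylbut-2-en-1-yl)phenyl]-3-(4-methoxyphenyl)propan-1-one | COc1ccc(CCC(=O)c2c(OCC(C)(C)O)cc(O)c(CC=C(C)C)c2O)cc1 | intermediate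
14 | paraformaldehyde (as formaldehyde) | C=O | starting material
15 | 2,4-dihydroxy-6-(2-hydroxy-2-methylpropoxy)-5-[3-(4-methoxyphenyl)propanoyl]-3-(3-methylbut-2-en-1-yl)benzaldehyde | COc1ccc(CCC(=O)c2c(OCC(C)(C)O)c(C=O)c(O)c(CC=C(C)C)c2O)cc1 | intermediate
16 | 2,4-bis[(tert-butyldimethylsilyl)oxy]-6-(2-hydroxy-2-methylpropoxy)-5-[3-(4-methoxyphenyl)propanoyl]-3-(3-methylbut-2-en-1-yl)benzaldehyde | COc1ccc(CCC(=O)c2c(OCC(C)(C)O)c(C=O)c(O[Si](C)(C)C(C)(C)C)c(CC=C(C)C)c2O[Si](C)(C)C(C)(C)C)cc1 | intermediate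
17 | (E)-2,4,6-tri(propan-2-yl)benzenesulfonylhydrazone of 16 | COc1ccc(CCC(=O)c2c(OCC(C)(C)O)c(/C=N/NS(=O)(=O)c3c(C(C)C)cc(C(C)C)cc3C(C)C)c(O[Si](C)(C)C(C)(C)C)c(CC=C(C)C)c2O[Si](C)(C)C(C)(C)C)cc1 | intermediate
18 | 1-[2,4-bis[(tert-butyldimethylsilyl)oxy]-5-(diazomethyl)-6-(2-hydroxy-2-methylpropoxy)-3-(3-methylbut-2-en-1-yl)phenyl]-3-(4-methoxyphenyl)propan-1-one (not isolated) | COc1ccc(CCC(=O)c2c(OCC(C)(C)O)c(C=[N+]=[N-])c(O[Si](C)(C)C(C)(C)C)c(CC=C(C)C)c2O[Si](C)(C)C(C)(C)C)cc1 | intermediate
19 | 1-[(2S)-4,6-bis[(tert-butyldimethylsilyl)oxy]-2-(2-hydroxypropan-2-yl)-5-(3-methylbut-2-en-1-yl)-2,3-dihydro-1-benzofuran-7-yl]-3-(4-methoxyphenyl)propan-1-one | COc1ccc(CCC(=O)c2c(O[Si](C)(C)C(C)(C)C)c(CC=C(C)C)c(O[Si](C)(C)C(C)(C)C)c3c2O[C@H](C(C)(C)O)C3)cc1 | intermediate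
20 | 1-[(2S)-4,6-dihydroxy-2-(2-hydroxypropan-2-yl)-5-(3-methylbut-2-en-1-yl)-2,3-dihydro-1-benzofuran-7-yl]-3-(4-methoxyphenyl)propan-1-one | COc1ccc(CCC(=O)c2c(O)c(CC=C(C)C)c(O)c3c2O[C@H](C(C)(C)O)C3)cc1 | target

**Step count**

Total steps: 11. Longest linear sequence: 11 steps (1 and 2 to 20).

**Steps most likely to fail**

1. Step 10 (proposed new method). The diazo carbon is flanked by a silyloxy and an alkoxy group, so capture by cobalt may be slow and azine formation or thermal decay of the diazo compound may win. Hydrogen abstraction from a non-benzylic, neopentyl-type OCH2 may be sluggish, and facial control at the alpha-oxy radical may be insufficient.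
Fallback (known chemistry; O1–C2 closure by epoxide opening, stereocentre from an asymmetric epoxidation). It sets out from 5 and returns at 20. Palladium-catalysed O-alkylation of 5 (Pd(PPh3)4, tert-butyl 2-methylbut-3-en-2-yl carbonate, THF) would give the tertiary allyl ether 1-[2,4-bis(methoxymethoxy)-6-(2-methylbut-3-en-2-yloxy)phenyl]-3-(4-methoxyphenyl)propan-1-one F1. Ortho-Claisen rearrangement (toluene, reflux) would give the ortho-prenyl phenol 1-[2-hydroxy-4,6-bis(methoxymethoxy)-3-(3-methylbut-2-en-1-yl)phenyl]-3-(4-methoxyphenyl)propan-1-one F2. Acetylation (Ac2O, pyridine) would give the aryl acetate 3,5-bis(methoxymethoxy)-6-[3-(4-methoxyphenyl)propanoyl]-2-(3-methylbut-2-en-1-yl)phenyl acetate F3. Shi epoxidation (D-fructose-derived ketone, KHSO5, buffered MeCN/dimethoxymethane/H2O, 0 °C) is expected to give the (R)-epoxide 2-{[(2R)-3,3-dimethyloxiran-2-yl]methyl}-3,5-bis(methoxymethoxy)-6-[3-(4-methoxyphenyl)propanoyl]phenyl acetate F4. K2CO3 in MeOH would remove the acetate, and the phenoxide would open the epoxide 5-exo at the secondary carbon with inversion to the dihydrobenzofuran 1-[(2S)-2-(2-hydroxypropan-2-yl)-4,6-bis(methoxymethoxy)-2,3-dihydro-1-benzofuran-7-yl]-3-(4-methoxyphenyl)propan-1-one F5. HCl in MeOH (no prenyl group is present at this stage) would give the diphenol 1-[(2S)-4,6-dihydroxy-2-(2-hydroxypropan-2-yl)-2,3-dihydro-1-benzofuran-7-yl]-3-(4-methoxyphenyl)propan-1-one F6. C-prenylation of F6 with 6 (aqueous KOH, 0 °C) at the only free ring carbon would give 20.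

2. Step 7. Attack at the last, doubly flanked ring position may be slow, so that hydroxymethylation alpha to the magnesium-chelated ketone or diarylmethane formation competes.
Fallback (templated hydroxymethylation, then oxidation). It sets out from 13 and returns at 15. Heating 13 with PhB(OH)2, paraformaldehyde and catalytic propanoic acid in toluene with removal of water would give the cyclic phenylboronate across O4' and the new C5'–CH2 group, the 2-phenyl-4H-1,3,2-benzodioxaborinine F7. Boronate exchange with propane-1,3-diol would free the salicyl alcohol 1-[2,4-dihydroxy-5-(hydroxymethyl)-6-(2-hydroxy-2-methylpropoxy)-3-(3-methylbut-2-en-1-yl)phenyl]-3-(4-methoxyphenyl)propan-1-one F8. Oxidation of the benzylic alcohol with MnO2 (CH2Cl2, rt) would give 15.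

3. Step 6. Under acid, the phenols freed next to the prenyl group may add to its double bond (chroman formation) during acetal cleavage.
Fallback (fluoride-labile protection in place of acid-labile). It sets out from 4 and returns at 13. Treatment of 4 with 2-(trimethylsilyl)ethoxymethyl chloride and iPr2NEt would give the bis-SEM ether 1-[6-hydroxy-2,4-bis{[2-(trimethylsilyl)ethoxy]methoxy}phenyl]-3-(4-methoxyphenyl)propan-1-one F9. Alkylation with 6 (K2CO3, acetone) would give the prenyl ether 1-[6-(3-methylbut-2-en-1-yloxy)-2,4-bis{[2-(trimethylsilyl)ethoxy]methoxy}phenyl]-3-(4-methoxyphenyl)propan-1-one F10. Claisen–Cope rearrangement (PhNEt2, 200 °C) would give the phenol 1-[6-hydroxy-3-(3-methylbut-2-en-1-yl)-2,4-bis{[2-(trimethylsilyl)ethoxy]methoxy}phenyl]-3-(4-methoxyphenyl)propan-1-one F11. Opening of 11 (K2CO3, DMF, 100 °C) would give the ether 1-[6-(2-hydroxy-2-methylpropoxy)-3-(3-methylbut-2-en-1-yl)-2,4-bis{[2-(trimethylsilyl)ethoxy]methoxy}phenyl]-3-(4-methoxyphenyl)propan-1-one F12. Bu4NF with ethylenediamine (formaldehyde scavenger) in DMF at 60 °C would give 13 without acid.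

**Further compounds**

F1 | step 10 | 1-[2,4-bis(methoxymethoxy)-6-(2-methylbut-3-en-2-yloxy)phenyl]-3-(4-methoxyphenyl)propan-1-one | COc1ccc(CCC(=O)c2c(OC(C)(C)C=C)cc(OCOC)cc2OCOC)cc1
F2 | step 10 | 1-[2-hydroxy-4,6-bis(methoxymethoxy)-3-(3-methylbut-2-en-1-yl)phenyl]-3-(4-methoxyphenyl)propan-1-one | COc1ccc(CCC(=O)c2c(O)c(CC=C(C)C)c(OCOC)cc2OCOC)cc1
F3 | step 10 | 3,5-bis(methoxymethoxy)-6-[3-(4-methoxyphenyl)propanoyl]-2-(3-methylbut-2-en-1-yl)phenyl acetate | COc1ccc(CCC(=O)c2c(OC(C)=O)c(CC=C(C)C)c(OCOC)cc2OCOC)cc1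
F4 | step 10 | 2-{[(2R)-3,3-dimethyloxiran-2-yl]methyl}-3,5-bis(methoxymethoxy)-6-[3-(4-methoxyphenyl)propanoyl]phenyl acetate | COc1ccc(CCC(=O)c2c(OC(C)=O)c(C[C@H]3OC3(C)C)c(OCOC)cc2OCOC)cc1
F5 | step 10 | 1-[(2S)-2-(2-hydroxypropan-2-yl)-4,6-bis(methoxymethoxy)-2,3-dihydro-1-benzofuran-7-yl]-3-(4-methoxyphenyl)propan-1-one | COc1ccc(CCC(=O)c2c(OCOC)cc(OCOC)c3c2O[C@H](C(C)(C)O)C3)cc1
F6 | step 10 | 1-[(2S)-4,6-dihydroxy-2-(2-hydroxypropan-2-yl)-2,3-dihydro-1-benzofuran-7-yl]-3-(4-methoxyphenyl)propan-1-one | COc1ccc(CCC(=O)c2c(O)cc(O)c3c2O[C@H](C(C)(C)O)C3)cc1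
F7 | step 7 | 2-phenyl-4H-1,3,2-benzodioxaborinine across O4' and C5'-CH2 (cyclic phenylboronate of F8) | COc1ccc(CCC(=O)c2c(OCC(C)(C)O)c3COB(c4ccccc4)Oc3c(CC=C(C)C)c2O)cc1
F8 | step 7 | 1-[2,4-dihydroxy-5-(hydroxymethyl)-6-(2-hydroxy-2-methylpropoxy)-3-(3-methylbut-2-en-1-yl)phenyl]-3-(4-methoxyphenyl)propan-1-one | COc1ccc(CCC(=O)c2c(OCC(C)(C)O)c(CO)c(O)c(CC=C(C)C)c2O)cc1
F9 | step 6 | 1-[6-hydroxy-2,4-bis{[2-(trimethylsilyl)ethoxy]methoxy}phenyl]-3-(4-methoxyphenyl)propan-1-one | COc1ccc(CCC(=O)c2c(O)cc(OCOCC[Si](C)(C)C)cc2OCOCC[Si](C)(C)C)cc1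
F10 | step 6 | 1-[6-(3-methylbut-2-en-1-yloxy)-2,4-bis{[2-(trimethylsilyl)ethoxy]methoxy}phenyl]-3-(4-methoxyphenyl)propan-1-one | COc1ccc(CCC(=O)c2c(OCC=C(C)C)cc(OCOCC[Si](C)(C)C)cc2OCOCC[Si](C)(C)C)cc1
F11 | step 6 | 1-[6-hydroxy-3-(3-methylbut-2-en-1-yl)-2,4-bis{[2-(trimethylsilyl)ethoxy]methoxy}phenyl]-3-(4-methoxyphenyl)propan-1-one | COc1ccc(CCC(=O)c2c(O)cc(OCOCC[Si](C)(C)C)c(CC=C(C)C)c2OCOCC[Si](C)(C)C)cc1
F12 | step 6 | 1-[6-(2-hydroxy-2-methylpropoxy)-3-(3-methylbut-2-en-1-yl)-2,4-bis{[2-(trimethylsilyl)ethoxy]methoxy}phenyl]-3-(4-methoxyphenyl)propan-1-one | COc1ccc(CCC(=O)c2c(OCC(C)(C)O)cc(OCOCC[Si](C)(C)C)c(CC=C(C)C)c2OCOCC[Si](C)(C)C)cc1
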